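The hexasubstituted benzenoid ring A is cut at C4a–C5, C5–C6, C7–C8 and C8–CH3, which leaves a monocyclic 4-pyranone. The key step exploits the meta pair of oxygens at C5 and C7 flanking the C6 methyl. It also exploits the C4a=C8a bond, which ring A shares with the pyranone ring as its C3=C2 enol-ether bond. In one operation, a light-driven Wolff methyl shift, a ketene–ynol ether [2+2] addition, a 4π opening and a 6π closure assemble ring A with all six substituents placed. The precursor is a 6-icosyl-4-pyranone bearing a C(=N2)–C(=O)CH3 group at C2. Its partner is 1-(triisopropylsiloxy)propyne.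

Key step: step 6

Remark: the target has no stereocentre and no stereogenic double bond, and its side chain is read as unbranched icosyl (C20), so no stereocontrol is needed.

Step 1
Reactants: 1 pentane-2,4-dione; 2 methyl henicosanoate
Product: 4 hexacosane-2,4,6-trione, via dilithium pentane-2,4-dione dianion 3 (not isolated)
Conditions: 1 (2.2 equiv), LiN(i-Pr)2 (4.4 equiv), THF, 0 °C; then 2 (1 equiv), 0 °C → rt; 1 M HCl
Reagents that add atoms: none
Why: Claisen condensation of a 1,3-diketone dianion, in which the terminal carbanion of 3 is its most nucleophilic site and attacks the ester, while the surplus dianion takes up the acidic proton of the new triketone so that the costly ester 2 stays the limiting partner.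

Step 2
Reactants: 4 hexacosane-2,4,6-trione
Product: 5 2-icosyl-6-methyl-4H-pyran-4-one
Conditions: p-TsOH·H2O (0.2 equiv), toluene, reflux, Dean–Stark
Reagents that add atoms: none
Why: Acid-catalysed cyclodehydration of a 1,3,5-triketone, in which the enol oxygen of one outer carbonyl adds to the other and azeotropic loss of water should drive the hemiketal to the 4-pyranone, with hot toluene keeping the waxy substrate dissolved.

Step 3
Reactants: 5 2-icosyl-6-methyl-4H-pyran-4-one; 6 N-methoxy-N-methylacetamide
Product: 9 6-icosyl-2-(2-oxopropyl)-4H-pyran-4-one, via lithium dienolate 7 (not isolated), via lithium aminal alkoxide 8 (not isolated)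
Conditions: LiN(SiMe3)2 (1.1 equiv), THF, −78 °C, dilute 5 added slowly; 6 (1.5 equiv), −78 → 0 °C; 1 M HCl
Reagents that add atoms: none
Why: Lateral (vinylogous) deprotonation followed by a Weinreb ketone synthesis, in which the bulky amide base should take a proton from the open methyl faster than from the chain α-methylene, and adduct 8 holds until the acid quench so that the more acidic ketone 9 cannot protonate unreacted 7.

Step 4
Reactants: 9 6-icosyl-2-(2-oxopropyl)-4H-pyran-4-one
Product: 10 2-(1-diazo-2-oxopropyl)-6-icosyl-4H-pyran-4-one
Conditions: p-ABSA (1.2 equiv), DBU (1.2 equiv), CH2Cl2–MeCN, 0 °C, dark; used promptly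
Reagents that add atoms: 4-acetamidobenzenesulfonyl azide (p-ABSA), CC(=O)Nc1ccc(cc1)S(=O)(=O)N=[N+]=[N-]
Why: Regitz diazo transfer, in which the methylene of 9 lies between the ketone and the vinylogous acyl position C2 of the pyranone, so DBU should enolise it fully and the enolate attacks the terminal azide nitrogen before the adduct fragments to 10 and the sulfonamide.

Step 5
Reactants: 11 propyne
Product: 14 1-(triisopropylsiloxy)propyne, via 1-propynyllithium 12 (not isolated), via lithium prop-1-yn-1-olate 13 (not isolated)
Conditions: n-BuLi, THF, −78 °C; t-BuOOLi (from t-BuOOH and LiN(SiMe3)2, THF, −78 °C), −78 → 0 °C; i-Pr3SiOTf, −78 → 0 °C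
Reagents that add atoms: tert-butyl hydroperoxide, CC(C)(C)OO; triisopropylsilyl trifluoromethanesulfonate, CC(C)[Si](OS(=O)(=O)C(F)(F)F)(C(C)C)C(C)C
Why: Oxidation of a lithium acetylide by a lithium alkyl peroxide (displacement on the O–O bond) gives ynolate 13, which the bulky silyl triflate should silylate on oxygen and not on carbon, the established way to triisopropylsilyl ynol ethers.

Step 6
Reactants: 10 2-(1-diazo-2-oxopropyl)-6-icosyl-4H-pyran-4-one; 14 1-(triisopropylsiloxy)propyne
Product: 19 5-hydroxy-2-icosyl-6,8-dimethyl-7-(triisopropylsiloxy)-4H-chromen-4-one, via methyl(pyranonyl)ketene 15 (not isolated), via pyranonylcyclobutenone 16 (not isolated), via dienylketene 17 (not isolated), via cyclohexadienone 18 (not isolated)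
Conditions: 14 (2 equiv), degassed ClCH2CH2Cl (0.02 M), 405 nm LEDs, 20 °C until N2 evolution ends; solvent switched to toluene, 110 °C, dark
Reagents that add atoms: none
Why: Proposed new method: 405 nm light should excite only the diazo chromophore of 10, N2 leaves and the acetyl methyl migrates to the diazo carbon (Wolff rearrangement, C8–CH3) to give ketene 15, whose carbonyl carbon is attacked by the nucleophilic methyl-bearing carbon of 14 (C5–C6) while its α-carbon closes onto the siloxy carbon (C7–C8), a [2+2] cycloaddition that gives cyclobutenone 16. Heat opens 16 by conrotatory 4π cleavage of the old ketene C=C bond to dienylketene 17, and ring A, the one ring closed, forms by disrotatory 6π electrocyclisation of the ketene carbon onto pyranone C3 (C4a–C5), after which dienone 18 enolises to the hydrogen-bonded C5 phenol 19. The closest known reaction type is the photochemical Danheiser benzannulation of aryl and heteroaryl diazomethyl ketones with siloxyalkynes, and light-induced alkyl shifts of α-aryl-α-diazo ketones to aryl(alkyl)ketenes are known as well; what is new is the 4-pyranone C2=C3 bond as the vinyl unit and a disubstituted ketene born from a methyl shift. The step needs regioselectivity in the [2+2] event, secured by the polarity of the ynol ether against the electrophilic ketene carbon, and should the partners join in a direct [4+2] sense instead, the isomer silylated at O5 and free at O7 would result, which step 7 converts into the same diol. It also needs the pyranonyl group to turn inward on ring opening, which the outward preference of the donor methyl favours and the reversibility of the opening corrects, and closure has a single site because the other neighbour of C2 is the ring oxygen. No stereocentre is kept, since the racemic quaternary carbon of 16 and the C4a–H centre of 18 vanish on ring opening and aromatisation.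

Step 7
Reactants: 19 5-hydroxy-2-icosyl-6,8-dimethyl-7-(triisopropylsiloxy)-4H-chromen-4-one
Product: 20 5,7-dihydroxy-2-icosyl-6,8-dimethyl-4H-chromen-4-one
Conditions: Bu4NF (1.2 equiv), AcOH (1.2 equiv), THF, 0 °C → rt
Reagents that add atoms: none
Why: Fluoride-induced cleavage of an aryl silyl ether, fast because of the strong Si–F bond and the good phenoxide leaving group, with the acetic acid buffer keeping the medium from opening the base-sensitive chromone ring.

Compound list
1 | pentane-2,4-dione | CC(=O)CC(C)=O | starting material
2 | methyl henicosanoate | CCCCCCCCCCCCCCCCCCCCC(=O)OC | starting material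
3 | dilithium dianion of pentane-2,4-dione (terminal and central carbon deprotonated) | [Li+].[Li+].C=C([O-])C=C(C)[O-] | intermediate
4 | hexacosane-2,4,6-trione | CCCCCCCCCCCCCCCCCCCCC(=O)CC(=O)CC(C)=O | intermediate
5 | 2-icosyl-6-methyl-4H-pyran-4-one | CCCCCCCCCCCCCCCCCCCCc1cc(=O)cc(C)o1 | intermediate
6 | N-methoxy-N-methylacetamide | CC(=O)N(C)OC | starting material
7 | lithium 6-icosyl-2-methylidene-2H-pyran-4-olate (lateral dienolate of 5) | [Li+].C=C1C=C([O-])C=C(CCCCCCCCCCCCCCCCCCCC)O1 | intermediate
8 | lithium 1-(6-icosyl-4-oxo-4H-pyran-2-yl)-2-[methoxy(methyl)amino]propan-2-olate (racemic) | [Li+].CCCCCCCCCCCCCCCCCCCCc1cc(=O)cc(CC(C)([O-])N(C)OC)o1 | intermediate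
9 | 6-icosyl-2-(2-oxopropyl)-4H-pyran-4-one | CCCCCCCCCCCCCCCCCCCCc1cc(=O)cc(CC(C)=O)o1 | intermediate
10 | 2-(1-diazo-2-oxopropyl)-6-icosyl-4H-pyran-4-one | CCCCCCCCCCCCCCCCCCCCc1cc(=O)cc(C(=[N+]=[N-])C(C)=O)o1 | intermediate
11 | propyne | CC#C | starting material
12 | 1-propynyllithium | [Li]C#CC | intermediate
13 | lithium prop-1-yn-1-olate | [Li+].CC#C[O-] | intermediate
14 | 1-(triisopropylsiloxy)propyne | CC#CO[Si](C(C)C)(C(C)C)C(C)C | intermediate
15 | 2-(6-icosyl-4-oxo-4H-pyran-2-yl)prop-1-en-1-one, the methyl(pyranonyl)ketene | CCCCCCCCCCCCCCCCCCCCc1cc(=O)cc(C(C)=C=O)o1 | intermediate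
16 | 4-(6-icosyl-4-oxo-4H-pyran-2-yl)-2,4-dimethyl-3-(triisopropylsiloxy)cyclobut-2-en-1-one (racemic) | CC1=C(O[Si](C(C)C)(C(C)C)C(C)C)C(C)(c2cc(=O)cc(CCCCCCCCCCCCCCCCCCCC)o2)C1=O | intermediate
17 | (3E)-4-(6-icosyl-4-oxo-4H-pyran-2-yl)-2-methyl-3-(triisopropylsiloxy)penta-1,3-dien-1-one (pyranonyl cis to the ketene arm) | O=C=C(C)/C(O[Si](C(C)C)(C(C)C)C(C)C)=C(/C)c1cc(=O)cc(CCCCCCCCCCCCCCCCCCCC)o1 | intermediate
18 | 2-icosyl-6,8-dimethyl-7-(triisopropylsiloxy)-4aH-chromene-4,5-dione (racemic) | CCCCCCCCCCCCCCCCCCCCC1=CC(=O)C2C(=O)C(C)=C(O[Si](C(C)C)(C(C)C)C(C)C)C(C)=C2O1 | intermediate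
19 | 5-hydroxy-2-icosyl-6,8-dimethyl-7-(triisopropylsiloxy)-4H-chromen-4-one | CCCCCCCCCCCCCCCCCCCCc1cc(=O)c2c(O)c(C)c(O[Si](C(C)C)(C(C)C)C(C)C)c(C)c2o1 | intermediate
20 | 5,7-dihydroxy-2-icosyl-6,8-dimethyl-4H-chromen-4-one | CCCCCCCCCCCCCCCCCCCCc1cc(=O)c2c(O)c(C)c(O)c(C)c2o1 | target

Total step count: 7. Longest linear sequence: 6 (steps 1, 2, 3, 4, 6, 7); step 5 runs in parallel.

Steps most likely to fail

Step 6. Several things may go wrong:
- The carbene may be lost before the methyl shift, by capture by the alkyne or by a hydrogen shift after oxirene scrambling.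
- The ketene may self-condense.
- The cascade may stall before the 6π closure.

The fallback gives up the annulation and builds the pyranone ring onto a ready-made ring A by known chemistry. It sets out from 2 and comes back at 20. Commercial 2,4,6-trihydroxyacetophenone is C-methylated twice (MeI, NaOMe, MeOH) to 1-(2,4,6-trihydroxy-3,5-dimethylphenyl)ethan-1-one F1. Its lithium polyanion (LiN(SiMe3)2, 5 equiv, THF, −78 °C → rt) undergoes Claisen condensation with 2 at the acetyl carbon to give 1-(2,4,6-trihydroxy-3,5-dimethylphenyl)tricosane-1,3-dione F2. AcOH with catalytic H2SO4 at 95 °C cyclodehydrates this to 20. The two ortho hydroxyls are equivalent, so only one chromone can form.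

Step 3. Capture of the delocalised anion by the amide may be sluggish. That leaves time for proton exchange between anion and neutral pyranone, which erodes the kinetic preference for the methyl over the chain α-methylene and allows self-condensation. The fallback makes the C–C bond at the alcohol oxidation level. It sets out from 5 and comes back at 9. Anion 7 is trapped at −78 °C by acetaldehyde, a much faster electrophile (aldol addition), to give racemic 2-(2-hydroxypropyl)-6-icosyl-4H-pyran-4-one F3. Dess–Martin periodinane (NaHCO3, CH2Cl2, rt) then oxidises F3 to 9 under neutral conditions that avoid β-elimination.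

Step 4. Three processes may interfere during a prolonged basic reaction:
- base-induced opening of the pyranone,
- azo coupling of the enolate with the product,
- slow 1,5-electrocyclisation of the vinylogous diazo unit.

The fallback is a base-free diazo transfer through an aminomethylene ketone. It sets out from 9 and comes back at 10. DMF dimethyl acetal (toluene, rt → 50 °C) condenses at the doubly activated methylene to give 4-(dimethylamino)-3-(6-icosyl-4-oxo-4H-pyran-2-yl)but-3-en-2-one F4. Tosyl azide (CH2Cl2, rt) adds across the enamine bond, and the triazoline fragments to 10 and a sulfonylformamidine.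

Further compounds
F1 | step 6 | 1-(2,4,6-trihydroxy-3,5-dimethylphenyl)ethan-1-one | CC(=O)c1c(O)c(C)c(O)c(C)c1O
F2 | step 6 | 1-(2,4,6-trihydroxy-3,5-dimethylphenyl)tricosane-1,3-dione | CCCCCCCCCCCCCCCCCCCCC(=O)CC(=O)c1c(O)c(C)c(O)c(C)c1O
F3 | step 3 | 2-(2-hydroxypropyl)-6-icosyl-4H-pyran-4-one (racemic) | CCCCCCCCCCCCCCCCCCCCc1cc(=O)cc(CC(C)O)o1
F4 | step 4 | 4-(dimethylamino)-3-(6-icosyl-4-oxo-4H-pyran-2-yl)but-3-en-2-one | CCCCCCCCCCCCCCCCCCCCc1cc(=O)cc(C(=CN(C)C)C(C)=O)o1
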